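The readings are calculated for substances that don't exist; the scatter is artificial.

**One question.** 5 questions stand here, and they come down to one: does the way of adding change the bis adduct at 5.0 h?

| flask | substrate | coupling partner | remark | time |
|---|---|---|---|---|
| cedar | 0.20 M | 0.40 M | run made earlier |  |
| ash | 0.20 M | 0.20 M | run made earlier |  |
| maple | 0.20 M | 0.30 M | run made earlier |  |
| spring | 0.20 M | 0.400 M (in portions, 4, over 1.0 h) | first portion at the start, last at 1.0 h | 5.0 h |
| dusk | 0.20 M (fed, over 1.0 h) | 0.400 M | all else is in the flask from the start; the feed brings no volume worth counting | 5.0 h |
| midnight | 0.20 M | 0.400 M | everything together at the start | 5.0 h |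
| winter | 0.20 M | 0.400 M (fed, over 1.0 h) | all else is in the flask from the start; the feed brings no volume worth counting | 5.0 h |

| run | time / h | bis adduct / % |
|---|---|---|
| cedar | 0.333 | 5.9 |
| cedar | 1.00 | 21.5 |
| cedar | 2.00 | 35.3 |
| cedar | 2.50 | 38.7 |
| cedar | 4.00 | 39.5 |
| cedar | 5.00 | 40.3 |
| ash | 0.417 | 2.1 |
| ash | 0.667 | 4.6 |
| ash | 1.00 | 8.1 |
| ash | 2.00 | 16.4 |
| ash | 3.00 | 20.1 |
| ash | 5.00 | 26.0 |
| maple | 0.833 | 12.6 |
| maple | 1.50 | 21.1 |
| maple | 2.50 | 29.4 |
| maple | 3.00 | 31.1 |
| maple | 4.00 | 34.9 |
| maple | 5.00 | 36.4 |

(scatter of a reading: 1 percentage point)

- which flask leads in amount of bis adduct, in percent of the substrate charged ("all alike" within 1.5 percentage points) (spring / dusk / midnight / winter / all alike)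
- how much bis adduct is there at the end, in percent of the substrate charged: spring
- how much bis adduct is there at the end, in percent of the substrate charged: dusk
- how much bis adduct is there at the end, in percent of the substrate charged: midnight
- how much bis adduct is there at the end, in percent of the substrate charged: winter

- what was read earlier has a scatter of 1 percentage point, one standard deviation

**Early extreme.** Midnight has the charges of cedar, so one extreme is already solved. Every molecule starts at time zero, and cedar reads 40.3% at the end.

**Late extreme.** In the other extreme, whatever is dosed waits and enters whole when the dosing ends, at 1.0 h. That flask is cedar with its clock started late, so it ends where cedar stood 1.0 h before the end. One reading there carries a scatter of 1 percentage point, so I take the longer stretch: cedar climbs from 38.7% at 2.50 h to 40.3% at 5.00 h. At that slope the lost time costs 0.64 points. I call this the clock loss, the late slope of the curve times the dosing time.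

**Real flasks.** A dosed molecule enters somewhere between these extremes, so its clock runs late by between zero and 1.0 h. I therefore expect spring, dusk and winter to lie below midnight by about the clock loss or less. That is smaller than the margin of 1.5 points, so I commit to all alike.

**The result.** The forecast gives spring 37%, dusk 43%, midnight 40.5% and winter 35.5%, with dusk ahead, since “dusk gains slightly”. The flasks give spring 40.5%, dusk 40.3%, midnight 40.8% and winter 40.6%, which is all alike; midnight stands 0.50 points above dusk, less than the clock loss.

    substrate + coupling partner → first product + released group (k = 4.36 × 10⁻⁴ /M/s)
    coupling partner + first product → bis adduct + released group (k = 0.00166 /M/s)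
    coupling partner + bis adduct → triple product + released group (k = 2.58 × 10⁻⁴ /M/s)
    first product → side product (k = 3.81 × 10⁻⁵ /s)
    bis adduct → over-reaction product (k = 2.79 × 10⁻⁷ /s)

**Flat top.** A coupling partner molecule in midnight at 5.00 h can meet substrate, first product or bis adduct, and for the last two the selectivity factor, second rate constant over third, is 6.43. Weighted by first product at 6.61% and bis adduct at 40.8%, making bis adduct and turning it into triple product stand in midnight at a ratio of 1.04.

**Second flask.** Take dusk with 60.0% of its coupling partner charge. Between ash and maple, undosed, I read 30.2%, and ash's late slope gives a clock loss of 3 points, larger than cedar's 0.64 points, so I expect about 27.2% to 30.2%. The computed flask gives 29.3%.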